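**Strategy.** The γ-alkylidenebutenolide (ring atoms O1, C2, C3, C4, C5; exocyclic C5=C6) is read as the enol ester of a 2-(hydroxymethyl)acrylic acid with a vinyl ketone. The O1–C2 ester therefore serves as the tether, and ring-closing metathesis of a (Z)-1,3-dien-2-yl acrylate joins C3 to C4. This delivers the complete cross-conjugated lactone in one operation, with the Z geometry preset at the enolate stage, and expels only ethylene. The precursor is an acyclic dienyl ester carrying the intact furyl-diene chain, drawn from (E,E)-farnesyl bromide by furylmethyl coupling, terminal allylic oxidation and hydroxyl-directed asymmetric hydrogenation, which sets the lone stereocentre.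

Key step: step 12

Remark: the sense of induction in step 4 is assigned by analogy with the geraniol to citronellol case; should the first run show the opposite sense, the (R)-ligand is used with no other change.

**Step 1**
Reactants: 1 furan-3-ylmethanol
Product: 2 3-(chloromethyl)furan
Conditions: SOCl2, pyridine, Et2O, 0 °C
Reagents that add atoms: thionyl chloride O=S(Cl)Cl
Why: Chlorodehydroxylation of the primary furylmethyl alcohol through its chlorosulfite, buffered by pyridine so that the acid-sensitive furan is spared.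

**Step 2**
Reactants: 2 3-(chloromethyl)furan; 3 (2E,6E)-farnesyl bromide
Product: 5 3-[(3E,7E)-4,8,12-trimethyltrideca-3,7,11-trien-1-yl]furan, via (furan-3-ylmethyl)magnesium chloride 4 (not isolated)
Conditions: Mg turnings, THF, 0 °C to rt; then 3, Li2CuCl4 (3 mol %), THF, 0 °C
Reagents that add atoms: none
Why: Copper-catalysed Grignard cross-coupling with an allylic bromide should proceed by direct SN2 substitution at the primary allylic carbon with retention of the E geometry, a standard construction of 3-alkylfurans from the 3-furylmethyl Grignard reagent.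

**Step 3**
Reactants: 5 3-[(3E,7E)-4,8,12-trimethyltrideca-3,7,11-trien-1-yl]furan
Product: 6 (2E,6E,10E)-13-(furan-3-yl)-2,6,10-trimethyltrideca-2,6,10-trien-1-ol
Conditions: SeO2 (0.1 equiv), t-BuOOH (2 equiv), salicylic acid (0.1 equiv), CH2Cl2, 0 °C to rt, stopped at partial conversion (5 recovered and recycled)
Reagents that add atoms: selenium dioxide O=[Se]=O (catalytic oxygen carrier); tert-butyl hydroperoxide CC(C)(C)OO (terminal oxidant)
Why: Riley-type allylic oxidation (ene reaction, then [2,3]-sigmatropic shift) should attack the most accessible terminal isopropylidene unit and oxidise its E-methyl group, giving the E allylic alcohol.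

**Step 4**
Reactants: 6 (2E,6E,10E)-13-(furan-3-yl)-2,6,10-trimethyltrideca-2,6,10-trien-1-ol
Product: 7 (2S,6E,10E)-13-(furan-3-yl)-2,6,10-trimethyltrideca-6,10-dien-1-ol
Conditions: H2 (30 atm), Ru(OAc)2[(S)-BINAP] (1 mol %), MeOH, 20 °C
Reagents that add atoms: none
Why: Noyori hydroxyl-directed asymmetric hydrogenation, in which only the C2=C3 alkene can bind ruthenium through the alkoxide, so the two isolated trisubstituted alkenes and the furan should remain, and the C2 stereocentre (S) is set by the face selection of the BINAP ligand.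

**Step 5**
Reactants: 7 (2S,6E,10E)-13-(furan-3-yl)-2,6,10-trimethyltrideca-6,10-dien-1-ol
Product: 8 3-[(3E,7E,12S)-13-iodo-4,8,12-trimethyltrideca-3,7-dien-1-yl]furan
Conditions: iodine (I2), PPh3, imidazole, CH2Cl2, 0 °C to rt
Reagents that add atoms: iodine II
Why: Appel-type iodination (Garegg–Samuelsson conditions) replaces the primary hydroxyl by SN2 at CH2 and does not touch the adjacent stereocentre.

**Step 6**
Reactants: 8 3-[(3E,7E,12S)-13-iodo-4,8,12-trimethyltrideca-3,7-dien-1-yl]furan; 9 acrolein
Product: 11 (5S,9E,13E)-16-(furan-3-yl)-5,9,13-trimethylhexadeca-1,9,13-trien-3-ol (both C3 epimers), via primary alkyllithium 10 (not isolated)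
Conditions: t-BuLi (2.05 equiv), Et2O/pentane, −78 °C; then 9, −78 °C; then H2O
Reagents that add atoms: none
Why: Lithium–iodine exchange, which is much faster at −78 °C than furan metalation, gives the primary alkyllithium that adds 1,2 to acrolein; the new carbinol centre forms unselectively, which is irrelevant because it is oxidised in step 7.

**Step 7**
Reactants: 11 (5S,9E,13E)-16-(furan-3-yl)-5,9,13-trimethylhexadeca-1,9,13-trien-3-ol
Product: 12 (5S,9E,13E)-16-(furan-3-yl)-5,9,13-trimethylhexadeca-1,9,13-trien-3-one
Conditions: Dess–Martin periodinane, CH2Cl2, 0 °C; used promptly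
Reagents that add atoms: none
Why: Dess–Martin oxidation of the secondary allylic alcohol under mild conditions should give the vinyl ketone without conjugate addition, and the C5 stereocentre, being beta to the carbonyl, cannot epimerise.

**Step 8**
Reactants: 13 ethyl 2-(hydroxymethyl)prop-2-enoate
Product: 14 ethyl 2-{[(tert-butyldimethylsilyl)oxy]methyl}prop-2-enoate
Conditions: TBSCl, imidazole, DMF, 0 °C to rt
Reagents that add atoms: tert-butyldimethylsilyl chloride CC(C)(C)[Si](C)(C)Cl
Why: Standard silylation masks the primary allylic hydroxyl so that the acid can later be activated as an acyl donor.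

**Step 9**
Reactants: 14 ethyl 2-{[(tert-butyldimethylsilyl)oxy]methyl}prop-2-enoate
Product: 15 2-{[(tert-butyldimethylsilyl)oxy]methyl}prop-2-enoic acid
Conditions: LiOH·H2O, THF/H2O, 0 °C; then 1 M HCl to pH 4, 0 °C
Reagents that add atoms: lithium hydroxide [Li+].[OH-]
Why: Saponification at low temperature, where the primary TBS ether survives and hydroxide should attack the ester carbonyl faster than the hindered 2-substituted acrylate terminus.

**Step 10**
Reactants: 15 2-{[(tert-butyldimethylsilyl)oxy]methyl}prop-2-enoic acid (two molecules are consumed per molecule of 16)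
Product: 16 2-{[(tert-butyldimethylsilyl)oxy]methyl}prop-2-enoic anhydride
Conditions: DCC (0.5 equiv relative to 15), CH2Cl2, 0 °C to rt; filtration
Reagents that add atoms: 2-{[(tert-butyldimethylsilyl)oxy]methyl}prop-2-enoic acid (the second molecule of 15) C=C(CO[Si](C)(C)C(C)(C)C)C(=O)O
Why: Carbodiimide-mediated dehydrative self-condensation, in which one molecule of 15 adds to DCC to give the O-acylisourea and this acylates a second molecule of 15, gives the symmetrical anhydride, a neutral acyl donor compatible with the silyl ether.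

**Step 11**
Reactants: 12 (5S,9E,13E)-16-(furan-3-yl)-5,9,13-trimethylhexadeca-1,9,13-trien-3-one; 16 2-{[(tert-butyldimethylsilyl)oxy]methyl}prop-2-enoic anhydride
Product: 18 (3Z,5S,9E,13E)-16-(furan-3-yl)-5,9,13-trimethylhexadeca-1,3,9,13-tetraen-3-yl 2-{[(tert-butyldimethylsilyl)oxy]methyl}prop-2-enoate, via lithium (Z)-dienolate 17 (not isolated)
Conditions: LiN(SiMe3)2 (1.1 equiv), THF, −78 °C (12 added dropwise); then cannulated into 16 (1.5 equiv), THF, −78 to −20 °C
Reagents that add atoms: none
Why: Kinetic deprotonation at the only enolisable position (C4) gives the cross-conjugated lithium dienolate, expected mainly with the chain cis to oxygen because the other geometry suffers allylic strain between the branched C5 substituent and the vinyl group, and quenching a lithium enolate with a carboxylic anhydride is the classical O-acylation route to enol esters with retention of enolate geometry.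

**Step 12**
Reactants: 18 (3Z,5S,9E,13E)-16-(furan-3-yl)-5,9,13-trimethylhexadeca-1,3,9,13-tetraen-3-yl 2-{[(tert-butyldimethylsilyl)oxy]methyl}prop-2-enoate
Product: 19 (5Z)-3-{[(tert-butyldimethylsilyl)oxy]methyl}-5-[(2S,6E,10E)-13-(furan-3-yl)-2,6,10-trimethyltrideca-6,10-dien-1-ylidene]furan-2(5H)-one
Conditions: second-generation Grubbs catalyst RuCl2(=CHPh)(PCy3)(H2IMes) (10 mol %, two portions), toluene (0.002 M), 80 °C, argon sparge
Reagents that add atoms: none
Why: Proposed new method: ring-closing metathesis of a 1,3-dien-2-yl acrylate is not an established substrate class; the closest known reactions are the RCM of allyl methacrylate-type esters to alpha-substituted butenolides with second-generation ruthenium catalysts and ene–diene RCM through ruthenium vinylcarbenes. The catalyst should initiate at the only monosubstituted alkene, the CH2=CH terminus of the diene, giving a vinylcarbene at the future C4 that adds intramolecularly across the 1,1-disubstituted acrylate C=CH2 and cycloreverts to release ethylene and form the C3=C4 bond. The five-membered lactone thus closes through a ruthenacyclobutane ([2+2] addition, then cycloreversion), helped by the s-trans diene conformation and by the gain of the fully conjugated dienoate. No stereocentre is created: the Z geometry of C5=C6 is carried over from 18, and the remote (S)-methyl centre is untouched. The step needs chemoselectivity for the two terminal alkene carbons over four other C=C units and the furan, and ring closure over oligomerisation; the first is secured by the trisubstituted or enol-ester nature of the other alkenes, the second by high dilution.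

**Step 13**
Reactants: 19 (5Z)-3-{[(tert-butyldimethylsilyl)oxy]methyl}-5-[(2S,6E,10E)-13-(furan-3-yl)-2,6,10-trimethyltrideca-6,10-dien-1-ylidene]furan-2(5H)-one
Product: 20 (5Z)-5-[(2S,6E,10E)-13-(furan-3-yl)-2,6,10-trimethyltrideca-6,10-dien-1-ylidene]-3-(hydroxymethyl)furan-2(5H)-one
Conditions: HF·pyridine, pyridine/THF, 0 °C to rt
Reagents that add atoms: none
Why: Buffered fluoride cleavage of the primary silyl ether, under which the enol lactone, the furan and the trisubstituted alkenes should be stable.

**Compound list**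

1 | furan-3-ylmethanol | OCc1ccoc1 | starting material
2 | 3-(chloromethyl)furan | ClCc1ccoc1 | intermediate
3 | (2E,6E)-farnesyl bromide, (2E,6E)-1-bromo-3,7,11-trimethyldodeca-2,6,10-triene | BrC/C=C(\C)CC/C=C(\C)CCC=C(C)C | starting material
4 | (furan-3-ylmethyl)magnesium chloride | Cl[Mg]Cc1ccoc1 | intermediate (not isolated)
5 | 3-[(3E,7E)-4,8,12-trimethyltrideca-3,7,11-trien-1-yl]furan | C/C(=C\CCc1ccoc1)CC/C=C(\C)CCC=C(C)C | intermediate
6 | (2E,6E,10E)-13-(furan-3-yl)-2,6,10-trimethyltrideca-2,6,10-trien-1-ol | C/C(=C\CCc1ccoc1)CC/C=C(\C)CC/C=C(\C)CO | intermediate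
7 | (2S,6E,10E)-13-(furan-3-yl)-2,6,10-trimethyltrideca-6,10-dien-1-ol | C/C(=C\CCc1ccoc1)CC/C=C(\C)CCC[C@H](C)CO | intermediate
8 | 3-[(3E,7E,12S)-13-iodo-4,8,12-trimethyltrideca-3,7-dien-1-yl]furan | C/C(=C\CCc1ccoc1)CC/C=C(\C)CCC[C@H](C)CI | intermediate
9 | acrolein, prop-2-enal | C=CC=O | starting material
10 | primary alkyllithium from 8 (configuration at the methyl-bearing carbon unchanged) | C/C(=C\CCc1ccoc1)CC/C=C(\C)CCC[C@H](C)C[Li] | intermediate (not isolated)
11 | (5S,9E,13E)-16-(furan-3-yl)-5,9,13-trimethylhexadeca-1,9,13-trien-3-ol (both C3 epimers) | C/C(=C\CCc1ccoc1)CC/C=C(\C)CCC[C@H](C)CC(O)C=C | intermediate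
12 | (5S,9E,13E)-16-(furan-3-yl)-5,9,13-trimethylhexadeca-1,9,13-trien-3-one | C/C(=C\CCc1ccoc1)CC/C=C(\C)CCC[C@H](C)CC(=O)C=C | intermediate
13 | ethyl 2-(hydroxymethyl)prop-2-enoate | C=C(CO)C(=O)OCC | starting material
14 | ethyl 2-{[(tert-butyldimethylsilyl)oxy]methyl}prop-2-enoate | C=C(CO[Si](C)(C)C(C)(C)C)C(=O)OCC | intermediate
15 | 2-{[(tert-butyldimethylsilyl)oxy]methyl}prop-2-enoic acid | C=C(CO[Si](C)(C)C(C)(C)C)C(=O)O | intermediate
16 | 2-{[(tert-butyldimethylsilyl)oxy]methyl}prop-2-enoic anhydride | C=C(CO[Si](C)(C)C(C)(C)C)C(=O)OC(=O)C(=C)CO[Si](C)(C)C(C)(C)C | intermediate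
17 | lithium (3Z,5S,9E,13E)-16-(furan-3-yl)-5,9,13-trimethylhexadeca-1,3,9,13-tetraen-3-olate | C/C(=C\CCc1ccoc1)CC/C=C(\C)CCC[C@H](C)/C=C(/C=C)O[Li] | intermediate (not isolated)
18 | (3Z,5S,9E,13E)-16-(furan-3-yl)-5,9,13-trimethylhexadeca-1,3,9,13-tetraen-3-yl 2-{[(tert-butyldimethylsilyl)oxy]methyl}prop-2-enoate | C/C(=C\CCc1ccoc1)CC/C=C(\C)CCC[C@H](C)/C=C(/C=C)OC(=O)C(=C)CO[Si](C)(C)C(C)(C)C | intermediate
19 | (5Z)-3-{[(tert-butyldimethylsilyl)oxy]methyl}-5-[(2S,6E,10E)-13-(furan-3-yl)-2,6,10-trimethyltrideca-6,10-dien-1-ylidene]furan-2(5H)-one | C/C(=C\CCc1ccoc1)CC/C=C(\C)CCC[C@H](C)/C=C1/C=C(CO[Si](C)(C)C(C)(C)C)C(=O)O1 | intermediate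
20 | (5Z)-5-[(2S,6E,10E)-13-(furan-3-yl)-2,6,10-trimethyltrideca-6,10-dien-1-ylidene]-3-(hydroxymethyl)furan-2(5H)-one | C/C(=C\CCc1ccoc1)CC/C=C(\C)CCC[C@H](C)/C=C1/C=C(CO)C(=O)O1 | target

**Step count and risks**

Total step count: 13. Longest linear sequence: 10 (steps 1 to 7, then 11 to 13).

Steps most likely to fail:

Step 12 (Proposed new method). The ruthenium carbene may fail to form at, or propagate from, the acyloxy-substituted diene, for instance through chelation by the ester carbonyl or catalyst decay before the hindered 1,1-disubstituted acrylate is engaged; intermolecular cross-metathesis would then compete. The fallback closes the same C3=C4 bond on a conventional substrate by known chemistry. It sets out from 11: esterification with acid 15 (DCC, DMAP, CH2Cl2) would give the allylic ester (5S,9E,13E)-16-(furan-3-yl)-5,9,13-trimethylhexadeca-1,9,13-trien-3-yl 2-{[(tert-butyldimethylsilyl)oxy]methyl}prop-2-enoate F1. Its RCM (second-generation Grubbs catalyst RuCl2(=CHPh)(PCy3)(H2IMes), CH2Cl2, 40 °C), a known route to alpha-substituted butenolides, would give 3-{[(tert-butyldimethylsilyl)oxy]methyl}-5-[(2S,6E,10E)-13-(furan-3-yl)-2,6,10-trimethyltrideca-6,10-dien-1-yl]furan-2(5H)-one F2. Silylation (TIPSOTf, Et3N, CH2Cl2, 0 °C) would give the 2-(triisopropylsilyloxy)furan of F2 F3. Oxidation with one equivalent of dimethyldioxirane at −78 °C, where the silyloxyfuran should react far faster than the chain alkenes or the 3-alkylfuran, would give 3-{[(tert-butyldimethylsilyl)oxy]methyl}-5-hydroxy-5-[(2S,6E,10E)-13-(furan-3-yl)-2,6,10-trimethyltrideca-6,10-dien-1-yl]furan-2(5H)-one F4. Acetylation (Ac2O, pyridine, DMAP) would give the 5-acetoxy analogue of F4 F5, and DBU-mediated elimination of acetic acid, which should favour the more stable Z alkylidene, returns to the route at 19.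

Step 11. Enolisation may give incomplete geometric control, C-acylation may compete with O-acylation, and the vinyl ketone may polymerise under the amide base. The fallback fixes the geometry at a stable, purifiable stage. It sets out from 12: soft enolisation under equilibrating conditions (TMSCl, NaI, Et3N, MeCN, rt) should give the thermodynamically preferred {[(3Z,5S,9E,13E)-16-(furan-3-yl)-5,9,13-trimethylhexadeca-1,3,9,13-tetraen-3-yl]oxy}trimethylsilane F6, purified free of its E isomer. Cleavage with MeLi (THF, 0 °C) regenerates dienolate 17 as a single geometry without amide base, and its acylation with 16 returns to the route at 18. If a minor amount of the E dienyl ester is carried through, the derived E alkylidene lactone should be separable from 19 or isomerisable to the more stable Z form.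

Step 4. Enantio-discrimination may be insufficient for a 2-methyl-substituted trisubstituted allylic alcohol, a pattern less secure than the geraniol type, and remote alkenes may be slowly reduced at forcing pressure. The fallback moves the directing group to a carboxylic acid, for which the tiglic acid precedent is close. It sets out from 6: oxidation with MnO2 (CH2Cl2, rt) would give (2E,6E,10E)-13-(furan-3-yl)-2,6,10-trimethyltrideca-2,6,10-trienal F7. Oxidation with Ag2O (from AgNO3 and NaOH, EtOH/H2O), chosen to spare the furan, would give (2E,6E,10E)-13-(furan-3-yl)-2,6,10-trimethyltrideca-2,6,10-trienoic acid F8. Carboxylate-directed hydrogenation (H2, Ru(OAc)2[(S)-BINAP], MeOH), using the ligand enantiomer that turns tiglic acid into (S)-2-methylbutanoic acid, would give (2S,6E,10E)-13-(furan-3-yl)-2,6,10-trimethyltrideca-6,10-dienoic acid F9. Reduction with LiAlH4 (Et2O, 0 °C) returns to the route at 7.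

**Further compounds**

F1 | step 12 | (5S,9E,13E)-16-(furan-3-yl)-5,9,13-trimethylhexadeca-1,9,13-trien-3-yl 2-{[(tert-butyldimethylsilyl)oxy]methyl}prop-2-enoate (C3 epimers) | C/C(=C\CCc1ccoc1)CC/C=C(\C)CCC[C@H](C)CC(C=C)OC(=O)C(=C)CO[Si](C)(C)C(C)(C)C
F2 | step 12 | 3-{[(tert-butyldimethylsilyl)oxy]methyl}-5-[(2S,6E,10E)-13-(furan-3-yl)-2,6,10-trimethyltrideca-6,10-dien-1-yl]furan-2(5H)-one (C5 epimers) | C/C(=C\CCc1ccoc1)CC/C=C(\C)CCC[C@H](C)CC1C=C(CO[Si](C)(C)C(C)(C)C)C(=O)O1
F3 | step 12 | 2-(triisopropylsilyloxy)furan of F2, tert-butyl({5-[(2S,6E,10E)-13-(furan-3-yl)-2,6,10-trimethyltrideca-6,10-dien-1-yl]-2-[(triisopropylsilyl)oxy]furan-3-yl}methoxy)dimethylsilane | C/C(=C\CCc1ccoc1)CC/C=C(\C)CCC[C@H](C)Cc1cc(CO[Si](C)(C)C(C)(C)C)c(O[Si](C(C)C)(C(C)C)C(C)C)o1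
F4 | step 12 | 3-{[(tert-butyldimethylsilyl)oxy]methyl}-5-hydroxy-5-[(2S,6E,10E)-13-(furan-3-yl)-2,6,10-trimethyltrideca-6,10-dien-1-yl]furan-2(5H)-one (C5 epimers) | C/C(=C\CCc1ccoc1)CC/C=C(\C)CCC[C@H](C)CC1(O)C=C(CO[Si](C)(C)C(C)(C)C)C(=O)O1
F5 | step 12 | 5-acetoxy analogue of F4, 4-{[(tert-butyldimethylsilyl)oxy]methyl}-2-[(2S,6E,10E)-13-(furan-3-yl)-2,6,10-trimethyltrideca-6,10-dien-1-yl]-5-oxo-2,5-dihydrofuran-2-yl acetate | C/C(=C\CCc1ccoc1)CC/C=C(\C)CCC[C@H](C)CC1(OC(C)=O)C=C(CO[Si](C)(C)C(C)(C)C)C(=O)O1
F6 | step 11 | {[(3Z,5S,9E,13E)-16-(furan-3-yl)-5,9,13-trimethylhexadeca-1,3,9,13-tetraen-3-yl]oxy}trimethylsilane | C/C(=C\CCc1ccoc1)CC/C=C(\C)CCC[C@H](C)/C=C(/C=C)O[Si](C)(C)C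
F7 | step 4 | (2E,6E,10E)-13-(furan-3-yl)-2,6,10-trimethyltrideca-2,6,10-trienal | C/C(=C\CCc1ccoc1)CC/C=C(\C)CC/C=C(\C)C=O
F8 | step 4 | (2E,6E,10E)-13-(furan-3-yl)-2,6,10-trimethyltrideca-2,6,10-trienoic acid | C/C(=C\CCc1ccoc1)CC/C=C(\C)CC/C=C(\C)C(=O)O
F9 | step 4 | (2S,6E,10E)-13-(furan-3-yl)-2,6,10-trimethyltrideca-6,10-dienoic acid | C/C(=C\CCc1ccoc1)CC/C=C(\C)CCC[C@H](C)C(=O)O
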